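**Plan**

1. Retrosynthesis first removes the C2'-O isovalerate and the two silyl ethers, then opens the lactone bond O1-C2 to an (E)-2-hydroxycinnamate.
2. Ring A (C4a, C5, C6, C7, C8, C8a) carries the ring oxygen on C8a, the branched side chain on C8 and methoxy on C7 as three contiguous substituents, with the C4=C3 unit on C4a. This is the pattern a 1-methoxyalkyne gives in a vinylketene benzannulation, so ring A is cut at C8-C8a, C6-C7 and C4a-C8a.
3. The two fragments are a dienyl diazo ketone (C2, C3, C4, C4a, C5, C6, C8a; its C4a=C5 bond from a Wittig reaction) and a methoxyalkyne (C7, C8 and the side chain; its C8-C1' bond from an acetylide addition).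
4. Forward: the diazo ketone takes two steps and the alkyne six steps from prenol. Ring A closes in step 9 and the pyranone ring in step 10 by photoisomerisation and lactonisation. The triethylsilyl group is then exchanged for the isovalerate and the last silyl group is removed.
5. Stereochemistry: C2' comes from a Sharpless epoxidation of prenol with D-(−)-diisopropyl tartrate, and C1' from a Felkin-Anh addition of lithium methoxyacetylide to the α-silyloxy aldehyde. Both centres are spectators from step 9 onward.

Key step: step 9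

Remark: C1' is the side-chain carbon on C8 and C2' the next one. The ester is carried as ethyl and the two hydroxyls as silyl ethers, and the isovalerate is put on only after the rings are made. An ester next to the lithium alkoxide formed in the acetylide addition would invite acyl migration.

**Route**

Step 1
Reactants: 1 ethyl (E)-4-oxobut-2-enoate; 2 1-(triphenyl-λ5-phosphanylidene)propan-2-one
Product: 3 ethyl (2E,4E)-6-oxohepta-2,4-dienoate
Conditions: CH2Cl2, 23 °C
Reagents that add atoms: none
Why: Wittig olefination with a ketone-stabilised ylide is selective for the aldehyde and for the E alkene, so the (2E,4E)-dienone should form directly.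

Step 2
Reactants: 3 ethyl (2E,4E)-6-oxohepta-2,4-dienoate
Product: 5 ethyl (2E,4E)-7-diazo-6-oxohepta-2,4-dienoate, via trifluoroacetyl ketone 4 (not isolated)
Conditions: LiN(SiMe3)2, THF, −78 °C; CF3CO2CH2CF3, −78 °C; aqueous HCl work-up, crude 4 used at once; then MsN3, Et3N, H2O (1 equiv), MeCN, 23 °C
Reagents that add atoms: 2,2,2-trifluoroethyl trifluoroacetate, FC(F)(F)COC(=O)C(F)(F)F (atoms held only in 4); methanesulfonyl azide, CS(=O)(=O)N=[N+]=[N-]
Why: Detrifluoroacetylative diazo transfer: only the methyl group of 3 can be enolised, Claisen trifluoroacetylation activates it, and mesyl azide transfers the diazo group with loss of the trifluoroacetyl group; this avoids acylating diazomethane, which would add as a dipole to the electron-poor double bonds.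

Step 3
Reactants: 6 prenol (3-methylbut-2-en-1-ol)
Product: 7 (R)-(3,3-dimethyloxiran-2-yl)methanol
Conditions: Ti(OiPr)4 (5 mol %), D-(−)-diisopropyl tartrate (6 mol %), t-BuOOH, 4 Å molecular sieves, CH2Cl2, −20 °C
Reagents that add atoms: tert-butyl hydroperoxide, CC(C)(C)OO
Why: Sharpless asymmetric epoxidation; the D-(−)-tartrate ligand directs oxygen to the face of the allylic alcohol that gives the (2R)-epoxide, which fixes the future C2' centre.

Step 4
Reactants: 7 (R)-(3,3-dimethyloxiran-2-yl)methanol
Product: 8 (S)-3-methylbut-3-ene-1,2-diol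
Conditions: Ti(OiPr)4 (1.5 equiv), CH2Cl2, 23 °C; aqueous tartaric acid work-up
Reagents that add atoms: none
Why: Hydroxyl-directed Lewis-acid rearrangement of a 2,3-epoxy alcohol to an ene-diol: the titanium alkoxide of 7 activates the epoxide internally, the tertiary C3-O bond breaks and a methyl proton is lost, so the C2-O bond keeps its configuration (the descriptor changes from R to S only through the priority rules).

Step 5
Reactants: 8 (S)-3-methylbut-3-ene-1,2-diol
Product: 9 (S)-3-methyl-1,2-bis(triethylsilyloxy)but-3-ene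
Conditions: Et3SiCl, imidazole, DMF, 0 → 23 °C
Reagents that add atoms: chlorotriethylsilane, CC[Si](Cl)(CC)CC
Why: Standard silylation of both hydroxyls with a silyl chloride and imidazole.

Step 6
Reactants: 9 (S)-3-methyl-1,2-bis(triethylsilyloxy)but-3-ene
Product: 10 (S)-3-methyl-2-(triethylsilyloxy)but-3-enal
Conditions: (COCl)2, DMSO, CH2Cl2, −78 → −40 °C; Et3N, −78 °C; used crude
Reagents that add atoms: none
Why: Swern conditions cleave and oxidise a primary triethylsilyl ether in the presence of a secondary one, giving the α-silyloxy aldehyde in one operation; low temperature and immediate use guard against epimerisation and against migration of the double bond into conjugation.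

Step 7
Reactants: 10 (S)-3-methyl-2-(triethylsilyloxy)but-3-enal; 11 chloroacetaldehyde dimethyl acetal
Product: 13 (3R,4S)-1-methoxy-5-methyl-4-(triethylsilyloxy)hex-5-en-1-yn-3-ol, via lithium methoxyacetylide 12 (not isolated)
Conditions: Et2NH, n-BuLi, THF, 0 °C; 11, 0 °C; then 10, −78 °C; aqueous NH4Cl at −78 °C
Reagents that add atoms: none
Why: Double elimination of the chloroacetal with LiNEt2 gives lithium methoxyacetylide, which should add to the aldehyde under Felkin-Anh control (silyloxy group anti to the nucleophile, no chelation) to give mainly the 3,4-anti (3R,4S) carbinol; the minor syn isomer is removed by chromatography and the cold quench prevents silyl migration.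

Step 8
Reactants: 13 (3R,4S)-1-methoxy-5-methyl-4-(triethylsilyloxy)hex-5-en-1-yn-3-ol
Product: 14 (3R,4S)-3-(tert-butyldimethylsilyloxy)-1-methoxy-5-methyl-4-(triethylsilyloxy)hex-5-en-1-yne
Conditions: t-BuMe2SiCl, imidazole, DMF, 23 °C
Reagents that add atoms: tert-butyldimethylsilyl chloride, CC(C)(C)[Si](C)(C)Cl
Why: Silylation of a propargylic secondary alcohol under basic conditions, which the acid-sensitive ynol ether tolerates.

Step 9
Reactants: 5 ethyl (2E,4E)-7-diazo-6-oxohepta-2,4-dienoate; 14 (3R,4S)-3-(tert-butyldimethylsilyloxy)-1-methoxy-5-methyl-4-(triethylsilyloxy)hex-5-en-1-yne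
Product: 19 ethyl (E)-3-{3-[(1R,2S)-1-(tert-butyldimethylsilyloxy)-3-methyl-2-(triethylsilyloxy)but-3-enyl]-2-hydroxy-4-methoxyphenyl}prop-2-enoate, via dienylketene 15 (not isolated), via cyclobutenone 16 (not isolated), via ring-opened dienylketene 17 (not isolated), via cyclohexadienone 18 (not isolated)
Conditions: 5 (1.5 equiv, in portions), 14 (1.0 equiv), hν (300 nm, Pyrex), ClCH2CH2Cl, 23 °C; then 80 °C
Reagents that add atoms: none
Why: Irradiation expels N2 from 5 and Wolff rearrangement gives dienylketene 15, whose C=C=O unit adds [2+2] to the electron-rich alkyne to give cyclobutenone 16 (bonds C8-C8a and C6-C7); heating opens 16 by a four-electron conrotatory electrocyclic reaction to dienylketene 17, ring A closes by a thermal six-electron disrotatory electrocyclisation (bond C4a-C8a) to dienone 18, and tautomerisation gives phenol 19. The closest known reaction type is the Danheiser benzannulation in its photochemical Wolff form, which converts α,β-unsaturated α'-diazo ketones and 1-alkoxyalkynes into resorcinol monoethers. No stereocentre is created, since the sp3 ring carbons of 16 and 18 disappear on aromatisation and C1' and C2' are spectators. The step needs one regiochemistry, the side chain between the phenol and the methoxy group, and the polarisation of the ynol ether secures it because its nucleophilic carbon remote from oxygen bonds to the ketene carbonyl carbon. The ynol ether is a far better ketene partner than the 1,1-disubstituted alkene or the silyl ethers, and the (E,E)-geometry of 15 keeps the ketene from closing onto its own ester-bearing terminus.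

Step 10
Reactants: 19 ethyl (E)-3-{3-[(1R,2S)-1-(tert-butyldimethylsilyloxy)-3-methyl-2-(triethylsilyloxy)but-3-enyl]-2-hydroxy-4-methoxyphenyl}prop-2-enoate
Product: 21 8-[(1R,2S)-1-(tert-butyldimethylsilyloxy)-3-methyl-2-(triethylsilyloxy)but-3-enyl]-7-methoxy-2H-chromen-2-one, via Z-acrylate 20 (not isolated)
Conditions: hν (365 nm), MeCN (5 mM), 23 °C
Reagents that add atoms: none
Why: Photochemical E to Z isomerisation of a 2-hydroxycinnamate places the ester next to the phenol, and the cis isomer lactonises with loss of ethanol to close the pyranone ring; high dilution suppresses [2+2] photodimerisation of the coumarin.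

Step 11
Reactants: 21 8-[(1R,2S)-1-(tert-butyldimethylsilyloxy)-3-methyl-2-(triethylsilyloxy)but-3-enyl]-7-methoxy-2H-chromen-2-one
Product: 22 8-[(1R,2S)-1-(tert-butyldimethylsilyloxy)-2-hydroxy-3-methylbut-3-enyl]-7-methoxy-2H-chromen-2-one
Conditions: pyridinium p-toluenesulfonate (0.2 equiv), MeOH/CH2Cl2 (1:1), 0 → 23 °C
Reagents that add atoms: none
Why: Mild acid-catalysed methanolysis removes the more labile triethylsilyl ether and should leave the tert-butyldimethylsilyl ether on the shielded benzylic oxygen.

Step 12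
Reactants: 22 8-[(1R,2S)-1-(tert-butyldimethylsilyloxy)-2-hydroxy-3-methylbut-3-enyl]-7-methoxy-2H-chromen-2-one; 23 isovaleryl chloride
Product: 24 (1R,2S)-1-(tert-butyldimethylsilyloxy)-1-(7-methoxy-2-oxo-2H-chromen-8-yl)-3-methylbut-3-en-2-yl 3-methylbutanoate
Conditions: pyridine, DMAP (0.2 equiv), CH2Cl2, 0 → 23 °C
Reagents that add atoms: none
Why: DMAP-catalysed O-acylation of the secondary allylic alcohol proceeds with retention at C2', and the silyl group on the neighbouring oxygen rules out acyl migration at this stage.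

Step 13
Reactants: 24 (1R,2S)-1-(tert-butyldimethylsilyloxy)-1-(7-methoxy-2-oxo-2H-chromen-8-yl)-3-methylbut-3-en-2-yl 3-methylbutanoate
Product: 25 (1R,2S)-1-hydroxy-1-(7-methoxy-2-oxo-2H-chromen-8-yl)-3-methylbut-3-en-2-yl 3-methylbutanoate
Conditions: HF·pyridine, pyridine, THF, 0 → 23 °C
Reagents that add atoms: none
Why: Buffered fluoride desilylation; the medium is not basic enough for 1,2-acyl migration or lactone opening and not acidic enough to ionise the benzylic C-O bond, so both stereocentres and the ester position should be kept.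

**Compound list**

1 | ethyl (E)-4-oxobut-2-enoate | CCOC(=O)/C=C/C=O | starting material
2 | 1-(triphenyl-λ5-phosphanylidene)propan-2-one | CC(=O)C=P(c1ccccc1)(c1ccccc1)c1ccccc1 | starting material
3 | ethyl (2E,4E)-6-oxohepta-2,4-dienoate | CCOC(=O)/C=C/C=C/C(C)=O | intermediate
4 | ethyl (2E,4E)-8,8,8-trifluoro-6,8-dioxoocta-2,4-dienoate | CCOC(=O)/C=C/C=C/C(=O)CC(=O)C(F)(F)F | intermediate
5 | ethyl (2E,4E)-7-diazo-6-oxohepta-2,4-dienoate | CCOC(=O)/C=C/C=C/C(=O)C=[N+]=[N-] | intermediate
6 | prenol (3-methylbut-2-en-1-ol) | CC(C)=CCO | starting material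
7 | (R)-(3,3-dimethyloxiran-2-yl)methanol | OC[C@H]1OC1(C)C | intermediate
8 | (S)-3-methylbut-3-ene-1,2-diol | C=C(C)[C@H](O)CO | intermediate
9 | (S)-3-methyl-1,2-bis(triethylsilyloxy)but-3-ene | C=C(C)[C@H](O[Si](CC)(CC)CC)CO[Si](CC)(CC)CC | intermediate
10 | (S)-3-methyl-2-(triethylsilyloxy)but-3-enal | C=C(C)[C@H](O[Si](CC)(CC)CC)C=O | intermediate
11 | chloroacetaldehyde dimethyl acetal (2-chloro-1,1-dimethoxyethane) | COC(CCl)OC | starting material
12 | lithium methoxyacetylide | [Li]C#COC | intermediate
13 | (3R,4S)-1-methoxy-5-methyl-4-(triethylsilyloxy)hex-5-en-1-yn-3-ol | C=C(C)[C@H](O[Si](CC)(CC)CC)[C@H](O)C#COC | intermediate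
14 | (3R,4S)-3-(tert-butyldimethylsilyloxy)-1-methoxy-5-methyl-4-(triethylsilyloxy)hex-5-en-1-yne | C=C(C)[C@H](O[Si](CC)(CC)CC)[C@H](O[Si](C)(C)C(C)(C)C)C#COC | intermediate
15 | ethyl (2E,4E)-7-oxohepta-2,4,6-trienoate (dienylketene) | CCOC(=O)/C=C/C=C/C=C=O | intermediate
16 | ethyl (2E,4E)-5-{3-[(1R,2S)-1-(tert-butyldimethylsilyloxy)-3-methyl-2-(triethylsilyloxy)but-3-enyl]-2-methoxy-4-oxocyclobut-2-en-1-yl}penta-2,4-dienoate (both epimers at the ring CH) | C=C(C)[C@H](O[Si](CC)(CC)CC)[C@H](O[Si](C)(C)C(C)(C)C)C1=C(OC)C(/C=C/C=C/C(=O)OCC)C1=O | intermediate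
17 | ethyl (2E,4E,6E)-8-[(1R,2S)-1-(tert-butyldimethylsilyloxy)-3-methyl-2-(triethylsilyloxy)but-3-enyl]-7-methoxy-9-oxonona-2,4,6,8-tetraenoate | C=C(C)[C@H](O[Si](CC)(CC)CC)[C@H](O[Si](C)(C)C(C)(C)C)C(=C=O)/C(OC)=C\C=C\C=C\C(=O)OCC | intermediate
18 | ethyl (E)-3-{3-[(1R,2S)-1-(tert-butyldimethylsilyloxy)-3-methyl-2-(triethylsilyloxy)but-3-enyl]-4-methoxy-2-oxocyclohexa-3,5-dien-1-yl}prop-2-enoate (both epimers at the ring CH) | C=C(C)[C@H](O[Si](CC)(CC)CC)[C@H](O[Si](C)(C)C(C)(C)C)C1=C(OC)C=CC(/C=C/C(=O)OCC)C1=O | intermediate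
19 | ethyl (E)-3-{3-[(1R,2S)-1-(tert-butyldimethylsilyloxy)-3-methyl-2-(triethylsilyloxy)but-3-enyl]-2-hydroxy-4-methoxyphenyl}prop-2-enoate | C=C(C)[C@H](O[Si](CC)(CC)CC)[C@H](O[Si](C)(C)C(C)(C)C)c1c(OC)ccc(/C=C/C(=O)OCC)c1O | intermediate
20 | ethyl (Z)-3-{3-[(1R,2S)-1-(tert-butyldimethylsilyloxy)-3-methyl-2-(triethylsilyloxy)but-3-enyl]-2-hydroxy-4-methoxyphenyl}prop-2-enoate | C=C(C)[C@H](O[Si](CC)(CC)CC)[C@H](O[Si](C)(C)C(C)(C)C)c1c(OC)ccc(/C=C\C(=O)OCC)c1O | intermediate
21 | 8-[(1R,2S)-1-(tert-butyldimethylsilyloxy)-3-methyl-2-(triethylsilyloxy)but-3-enyl]-7-methoxy-2H-chromen-2-one | C=C(C)[C@H](O[Si](CC)(CC)CC)[C@H](O[Si](C)(C)C(C)(C)C)c1c(OC)ccc2ccc(=O)oc12 | intermediate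
22 | 8-[(1R,2S)-1-(tert-butyldimethylsilyloxy)-2-hydroxy-3-methylbut-3-enyl]-7-methoxy-2H-chromen-2-one | C=C(C)[C@H](O)[C@H](O[Si](C)(C)C(C)(C)C)c1c(OC)ccc2ccc(=O)oc12 | intermediate
23 | isovaleryl chloride (3-methylbutanoyl chloride) | CC(C)CC(=O)Cl | starting material
24 | (1R,2S)-1-(tert-butyldimethylsilyloxy)-1-(7-methoxy-2-oxo-2H-chromen-8-yl)-3-methylbut-3-en-2-yl 3-methylbutanoate | C=C(C)[C@H](OC(=O)CC(C)C)[C@H](O[Si](C)(C)C(C)(C)C)c1c(OC)ccc2ccc(=O)oc12 | intermediate
25 | (1R,2S)-1-hydroxy-1-(7-methoxy-2-oxo-2H-chromen-8-yl)-3-methylbut-3-en-2-yl 3-methylbutanoate | C=C(C)[C@H](OC(=O)CC(C)C)[C@H](O)c1c(OC)ccc2ccc(=O)oc12 | target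

**Step count and risks**

Total step count: 13. Longest linear sequence: 11 steps (steps 3 to 13, from prenol); the diazo ketone branch (steps 1 and 2) joins at step 9.

Steps most likely to fail:

Step 9. Two processes may go wrong. Under irradiation the C4=C5 double bond of 5 or of ketene 15 may isomerise, and the Z-ketene then closes by a six-electron reaction onto its own ester-bearing terminus. Alternatively, cycloaddition at the hindered alkyne carbon may be slow enough for the ketene to dimerise. The fallback keeps the benzannulation but removes the second double bond from the ketene; it sets out from alkyne 14 and ylide 2. Wittig reaction of 2 with commercial 2,2-dimethoxyacetaldehyde should give (E)-5,5-dimethoxypent-3-en-2-one F1. Trifluoroacetylation as in step 2 gives crude (E)-1,1,1-trifluoro-7,7-dimethoxyhept-5-ene-2,4-dione F2, and diazo transfer gives (E)-1-diazo-5,5-dimethoxypent-3-en-2-one F3, a plain enone-derived diazo ketone of the kind for which this benzannulation is best established. Irradiation and heating with 14 should give 6-(dimethoxymethyl)-3-methoxy-2-[(1R,2S)-1-(tert-butyldimethylsilyloxy)-3-methyl-2-(triethylsilyloxy)but-3-enyl]phenol F4. Oxalic acid on wet silica gel should unmask 2-hydroxy-4-methoxy-3-[(1R,2S)-1-(tert-butyldimethylsilyloxy)-3-methyl-2-(triethylsilyloxy)but-3-enyl]benzaldehyde F5, and Wittig olefination with Ph3P=CHCO2Et in CH2Cl2 at 23 °C comes back to the route at 19.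

Step 7. Facial selectivity in the acetylide addition may be poor, since lithium acetylides often give only modest Felkin-Anh preference with α-silyloxy aldehydes. The fallback replaces substrate control by catalyst control and sets out from 13 as the mixture of C3 epimers. Oxidation with MnO2 in CH2Cl2 should give (S)-1-methoxy-5-methyl-4-(triethylsilyloxy)hex-5-en-1-yn-3-one F6. Noyori transfer hydrogenation of this ynone with Ru[(S,S)-TsNCHPhCHPhNH](p-cymene) in i-PrOH at 23 °C, in which the alkynyl group takes the place of the aryl group of the usual substrates, should deliver the (3R) carbinol and return to the route at 13.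

Step 4. Isopropoxide may open the activated epoxide at C3 in competition with proton loss, and the small water-soluble diol may be lost on work-up. The fallback uses a base-mediated syn elimination on the protected epoxide and sets out from 7. Silylation (Et3SiCl, imidazole, DMF) gives (R)-[(3,3-dimethyloxiran-2-yl)methoxy]triethylsilane F7. Diethylaluminium 2,2,6,6-tetramethylpiperidide (from Et2AlCl and lithium 2,2,6,6-tetramethylpiperidide) in toluene at 0 °C should abstract a methyl proton and give (S)-3-methyl-1-(triethylsilyloxy)but-3-en-2-ol F8. A second silylation with Et3SiCl and imidazole comes back to the route at 9.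

**Further compounds**

F1 | step 9 | (E)-5,5-dimethoxypent-3-en-2-one | COC(OC)/C=C/C(C)=O
F2 | step 9 | (E)-1,1,1-trifluoro-7,7-dimethoxyhept-5-ene-2,4-dione | COC(OC)/C=C/C(=O)CC(=O)C(F)(F)F
F3 | step 9 | (E)-1-diazo-5,5-dimethoxypent-3-en-2-one | COC(OC)/C=C/C(=O)C=[N+]=[N-]
F4 | step 9 | 6-(dimethoxymethyl)-3-methoxy-2-[(1R,2S)-1-(tert-butyldimethylsilyloxy)-3-methyl-2-(triethylsilyloxy)but-3-enyl]phenol | C=C(C)[C@H](O[Si](CC)(CC)CC)[C@H](O[Si](C)(C)C(C)(C)C)c1c(OC)ccc(C(OC)OC)c1O
F5 | step 9 | 2-hydroxy-4-methoxy-3-[(1R,2S)-1-(tert-butyldimethylsilyloxy)-3-methyl-2-(triethylsilyloxy)but-3-enyl]benzaldehyde | C=C(C)[C@H](O[Si](CC)(CC)CC)[C@H](O[Si](C)(C)C(C)(C)C)c1c(OC)ccc(C=O)c1O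
F6 | step 7 | (S)-1-methoxy-5-methyl-4-(triethylsilyloxy)hex-5-en-1-yn-3-one | C=C(C)[C@H](O[Si](CC)(CC)CC)C(=O)C#COC
F7 | step 4 | (R)-[(3,3-dimethyloxiran-2-yl)methoxy]triethylsilane | CC[Si](CC)(CC)OC[C@H]1OC1(C)C
F8 | step 4 | (S)-3-methyl-1-(triethylsilyloxy)but-3-en-2-ol | C=C(C)[C@H](O)CO[Si](CC)(CC)CC
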